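**Compound numbering used throughout:** 1–5, 7, 8, 10–17, 19 and 20 are isolated compounds (20 is the target); 6, 9 and 18 form in the flask and are not isolated.

## The problem

Target 20 joins two oxygen heterocycles through one methylene carbon: C3 of a 6-ethyl-4-hydroxy-5-methyl-2H-pyran-2-one and C8 of a 5,7-dihydroxy-6-isobutyryl-2,2-dimethyl-2H-chromene. It has no stereocentre, so the whole difficulty lies in constitution and chemoselectivity. The benzene ring is fully substituted, and the pyran oxygen must sit para to the isobutyryl group (acyl at C6, bridge at C8). An acylphloroglucinol offers two kinds of oxygen for pyran closure, and the wrong one gives the 8-acyl isomer. The bridge links two enolic, carbon-nucleophilic partners; making it from a one-carbon electrophile tends to give symmetrical dimers. Three groups will not survive rough treatment. The chromene C3=C4 bond protonates at C3 to a cation stabilised by three ring oxygens, and it rules out hydrogenation. The acylphloroglucinol nucleus is easily oxidised and C-alkylated. The 4-hydroxypyranone is acidic and nucleophilic at C3 and O4. The feature that opens the key step lies in the pyranone: O1, C6 (ethyl) and C5 (methyl) are the enol of symmetrical pentan-3-one, and C2–C3–C4 with the bridge carbon on C3 is a monosubstituted malonyl unit.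

## Retrosynthesis

**20 ⇒ 19.** The two O–allyl bonds on the chromene phenols are cut. The phenols must be masked while an acid chloride is present. Allyl ethers are preferred over benzyl ethers (hydrogenolysis would reduce C3=C4) and over acetal ethers (acid removal threatens the chromene). The forward step needs zerovalent palladium and an allyl acceptor that outruns the pyranone enolate of 19.

**19 ⇒ 15 + 17.** The pyranone bonds C4–C5 and O1–C2 are cut. This removes a whole ring and leaves a symmetrical five-carbon enol ether 17 and a malonyl dichloride 15 that already carries the bridge and the complete chromene. The neighbouring cut at the bridge (C3–CH2) would join two enolic nucleophiles through a one-carbon electrophile. The neighbouring cut at C3–C4 and O1–C2 delivers the ring as an ether of the wrong tautomer. The forward reaction must acylate carbon before oxygen, use the malonyl unit only once, and keep liberated acid away from the chromene.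

**15 ⇒ 14 ⇒ 13 ⇒ 12 ⇒ 10 + 11.** Dichloride 15 comes from malonic acid 14 and this from diester 13 by functional-group changes. The C–H bonds at the bridge are then removed to give alkylidene 12, and its C=C bond is cut to aldehyde 10 and dimethyl malonate 11. The bridge carbon is thus the formyl carbon of 10. An open-chain malonate is preferred to a cyclic, more acidic one, whose alkylidene would be a competent heterodiene towards the neighbouring allyl ether. The forward steps need a condensation on a doubly ortho-substituted aldehyde, a conjugate reduction that spares the hindered ketone, and an acid chloride formation that liberates no strong acid.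

**10 ⇒ 8.** The pyran ring is opened at C4a–C4 and O1–C2, which leads back to aryl 1,1-dimethylpropargyl ether 8. Closing the ring on a free acylphloroglucinol passes through a quinone methide that can cyclise onto either flanking oxygen. In 8 both oxygens beside the acyl group are ethers and one ortho carbon carries the aldehyde, so the rearrangement has one carbon to go to and one oxygen to close onto. The forward reaction must proceed below the temperature at which allyl aryl ethers rearrange.

**8 ⇒ 7 ⇒ 5.** The two O–allyl bonds are cut to diphenol aldehyde 7, then the aryl–CHO bond to diphenol 5. Formylating at this stage uses the full activation of two free phenols and happens before any acid-sensitive chromene exists. Ether 5 is symmetrical, so its two open ring carbons are equivalent and only one aldehyde can form.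

**5 ⇒ 3 + 4 ⇒ 1 + 2.** The aryl O–C(propargylic) bond is cut to acylphloroglucinol 3 and tertiary propargylic chloride 4, and the aryl–acyl bond to phloroglucinol 1 and isobutyryl chloride 2. The forward alkylation must pick the para hydroxyl of 3. This is the most acidic one and the only one not engaged with the ketone.

**17 ⇒ 16.** The O–Si bond is cut to pentan-3-one 16. Its symmetry means only one enol ether constitution exists.

## Roads not taken

**Alternative 1:** The cut is chromene C4a–C4, with O1–C2 already present in an aryl 1,1-dimethylpropargyl ether; the substrate would be ether 5 itself. A cationic phosphine complex of monovalent gold such as Ph3PAuNTf2 activates the terminal alkyne, the ortho ring carbon attacks in 6-endo fashion, and protodeauration gives chromene diol A1.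
- Merits: O1–C2 is never broken, so the ring oxygen stays para to the acyl group even with both flanking phenols free. The ring closes at room temperature.
- Weak points: it solves the easier ring. A1 lacks the bridge carbon, which must then be introduced at C8 of an electron-rich, acid-sensitive chromene. The pyranone is still to be made or attached. Free phenols beside a Lewis-acidic metal invite alkyne hydration and further reaction of the product alkene.
- Comparison: in mildness, and in not needing the phenols blocked, this closure is better than the thermal one of step 5. The chosen plan sets three things against it. Formylation is done on 5 before a chromene exists. Blocking costs no extra step, because the allyl ethers are needed for the annulation anyway. The step count to aldehyde 10 is the same. The gold closure is kept as the reserve for step 5.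

**Alternative 2:** The cut is pyranone C3–C4 and O1–C2. Dioxinone A3 undergoes thermal cycloreversion to acylketene A5, which adds across silyl ketene acetal A4: ketene carbon to the nucleophilic carbon (C3–C4), acyl oxygen to the acetal carbon (O1–C2). Loss of silanol gives 2-methoxy-4-pyranone A2.
- Merits: the ring forms under neutral thermal conditions with no acid chloride and no liberated acid. The union is convergent and the substituents arrive in fixed positions.
- Weak points: A2 is the methyl ether of the wrong tautomer, so a demethylation is needed beside acetal removal, and both put the chromene at risk. A4 requires ester enolisation next to an enolisable isobutyryl ketone. Its side chain needs a two-carbon homologation of the aldehyde. A3 must be built separately from a β-keto ester. β-Substituted ketene acetals add sluggishly.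
- Comparison: the ring-forming event is gentler than step 11 and better on that count. The chosen plan sets against it direct formation of the free 4-hydroxy-2-pyranone, a one-step symmetrical partner 17, and a neutral final deprotection.

**Alternative 3:** The cut is C8a–O1. Zerovalent palladium inserts into the C8a–Br bond of bromo alcohol A7, the tertiary alkoxide binds, and C–O reductive elimination closes the pyran to chromene A6.
- Merits: the position of the ring oxygen is fixed by the bromine. Nothing depends on acidity differences between phenols or on the course of a pericyclic cascade, and the Z-alkene is set beforehand.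
- Weak points: the bromine occupies a position where phloroglucinol has an oxygen, so the symmetrical triphenol cannot be the start. An arene with bromine, a Z-hydroxyalkenyl chain, two protected phenols and the acyl group in defined positions needs a long sequence, including a Z-selective alkyne semireduction. Tertiary alkoxides are the most reluctant partners in C–O reductive elimination, and hydrodebromination competes. The Z-configured tertiary allylic alcohol ionises easily. A6 still lacks the bridge and the pyranone.
- Comparison: on regiochemical certainty by construction this road is the best of all. The chosen plan takes the same oxygen from phloroglucinol at no cost and reaches the same certainty by blocking, in far fewer steps.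

Key step: step 11

Remark on the chemistry: 17 is drawn as its Z isomer, the main one expected. Any E isomer reacts to the same pyranone, because the enol ether double bond becomes part of the aromatic ring.

## Route

Step 1
Reactants: 1 phloroglucinol; 2 isobutyryl chloride
Product: 3 2-methyl-1-(2,4,6-trihydroxyphenyl)propan-1-one
Conditions: AlCl3, PhNO2/CH2Cl2, 0 → 45 °C; then aq. HCl
Reagents that add atoms: none
Why: Friedel–Crafts C-acylation of the threefold-activated arene; the first acyl group deactivates the ring and binds AlCl3, so one equivalent of acid chloride should give the monoketone.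

Step 2
Reactants: 3 2-methyl-1-(2,4,6-trihydroxyphenyl)propan-1-one; 4 3-chloro-3-methylbut-1-yne
Product: 5 1-{2,6-dihydroxy-4-[(2-methylbut-3-yn-2-yl)oxy]phenyl}-2-methylpropan-1-one
Conditions: DBU (1 equiv), CuCl2 (cat.), MeCN, 0 °C
Reagents that add atoms: none
Why: Copper-catalysed propargylic O-alkylation of a phenoxide; one equivalent of DBU ionises the para hydroxyl, which is the most acidic (a vinylogous acid) and is not hydrogen-bonded to the ketone, so the tertiary ether should form there.

Step 3
Reactants: 5 1-{2,6-dihydroxy-4-[(2-methylbut-3-yn-2-yl)oxy]phenyl}-2-methylpropan-1-one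
Product: 7 2,4-dihydroxy-3-(2-methylpropanoyl)-6-[(2-methylbut-3-yn-2-yl)oxy]benzaldehyde, via iminium chloride 6 (not isolated)
Conditions: POCl3, DMF, MeCN, 0 °C → rt; then H2O
Reagents that add atoms: N,N-dimethylformamide, CN(C)C=O (formyl carbon); water, O (formyl oxygen)
Why: Vilsmeier–Haack formylation of a phloroglucinol-type ring; the two open ring carbons of 5 are equivalent and the first formyl group deactivates the ring against a second, and hydrolysis of iminium salt 6 on work-up gives the aldehyde before any chromene exists.

Step 4
Reactants: 7 2,4-dihydroxy-3-(2-methylpropanoyl)-6-[(2-methylbut-3-yn-2-yl)oxy]benzaldehyde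
Product: 8 2,4-bis(allyloxy)-3-(2-methylpropanoyl)-6-[(2-methylbut-3-yn-2-yl)oxy]benzaldehyde
Conditions: allyl bromide, K2CO3, DMF, 50 °C
Reagents that add atoms: allyl bromide, C=CCBr
Why: Williamson O-allylation; chelated o-acylphenoxides alkylate on oxygen in DMF, and capping both phenols leaves the later pyran closure only one oxygen and keeps phenols away from the acid chloride.

Step 5
Reactants: 8 2,4-bis(allyloxy)-3-(2-methylpropanoyl)-6-[(2-methylbut-3-yn-2-yl)oxy]benzaldehyde
Product: 10 5,7-bis(allyloxy)-2,2-dimethyl-6-(2-methylpropanoyl)-2H-chromene-8-carbaldehyde, via allenylphenol 9 (not isolated)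
Conditions: o-xylene, 140 °C
Reagents that add atoms: none
Why: Aromatic propargyl Claisen rearrangement to the only free ortho carbon, tautomerisation to allenylphenol 9, 1,5-hydrogen shift and oxa-6π electrocyclisation; only the former ether oxygen can close, which fixes the ring oxygen para to the isobutyryl group, and 1,1-dimethylpropargyl aryl ethers rearrange well below the temperature that allyl aryl ethers need.

Step 6
Reactants: 10 5,7-bis(allyloxy)-2,2-dimethyl-6-(2-methylpropanoyl)-2H-chromene-8-carbaldehyde; 11 dimethyl malonate
Product: 12 dimethyl 2-{[5,7-bis(allyloxy)-2,2-dimethyl-6-(2-methylpropanoyl)-2H-chromen-8-yl]methylidene}malonate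
Conditions: piperidine (cat.), AcOH (cat.), toluene, reflux, Dean–Stark trap
Reagents that add atoms: none
Why: Knoevenagel condensation with azeotropic removal of water; 2,6-dialkoxybenzaldehydes are slow but clean partners, and a dialkyl alkylidenemalonate is too poor a heterodiene to cycloadd to the neighbouring allyl ether.

Step 7
Reactants: 12 dimethyl 2-{[5,7-bis(allyloxy)-2,2-dimethyl-6-(2-methylpropanoyl)-2H-chromen-8-yl]methylidene}malonate
Product: 13 dimethyl 2-{[5,7-bis(allyloxy)-2,2-dimethyl-6-(2-methylpropanoyl)-2H-chromen-8-yl]methyl}malonate
Conditions: NaBH4, THF/MeOH, 0 °C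
Reagents that add atoms: none
Why: Conjugate hydride reduction of an arylidenemalonate, fast at 0 °C; the isopropyl ketone is flanked by two alkoxy groups and twisted out of the ring plane, so it should be reduced far more slowly.

Step 8
Reactants: 13 dimethyl 2-{[5,7-bis(allyloxy)-2,2-dimethyl-6-(2-methylpropanoyl)-2H-chromen-8-yl]methyl}malonate
Product: 14 2-{[5,7-bis(allyloxy)-2,2-dimethyl-6-(2-methylpropanoyl)-2H-chromen-8-yl]methyl}malonic acid
Conditions: LiOH, THF/MeOH/H2O, rt; then 1 M HCl, 0 °C
Reagents that add atoms: lithium hydroxide, [Li+].[OH-] (one oxygen of each carboxyl group)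
Why: Saponification of both methyl esters and cold acidification; the substituted malonic acid is kept near room temperature so that it does not decarboxylate.

Step 9
Reactants: 14 2-{[5,7-bis(allyloxy)-2,2-dimethyl-6-(2-methylpropanoyl)-2H-chromen-8-yl]methyl}malonic acid
Product: 15 2-{[5,7-bis(allyloxy)-2,2-dimethyl-6-(2-methylpropanoyl)-2H-chromen-8-yl]methyl}malonyl dichloride
Conditions: 1-chloro-N,N,2-trimethylprop-1-en-1-amine (2.2 equiv), CH2Cl2, 0 °C → rt; concentrate, use crude
Reagents that add atoms: 1-chloro-N,N,2-trimethylprop-1-en-1-amine, CC(C)=C(Cl)N(C)C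
Why: Acid chloride formation with an α-chloroenamine, which passes through an acyloxyiminium chloride and releases only a neutral amide, so no strong acid meets the chromene double bond.

Step 10
Reactants: 16 pentan-3-one
Product: 17 (Z)-3-(trimethylsilyloxy)pent-2-ene
Conditions: Me3SiOTf, Et3N, Et2O, 0 °C; distil
Reagents that add atoms: trimethylsilyl trifluoromethanesulfonate, C[Si](C)(C)OS(=O)(=O)C(F)(F)F
Why: Soft enolisation and O-silylation of a ketone with a silyl triflate and a tertiary amine; the ketone is symmetrical, so only one enol ether constitution can form.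

Step 11
Reactants: 15 2-{[5,7-bis(allyloxy)-2,2-dimethyl-6-(2-methylpropanoyl)-2H-chromen-8-yl]methyl}malonyl dichloride; 17 (Z)-3-(trimethylsilyloxy)pent-2-ene
Product: 19 3-{[5,7-bis(allyloxy)-2,2-dimethyl-6-(2-methylpropanoyl)-2H-chromen-8-yl]methyl}-6-ethyl-4-hydroxy-5-methyl-2H-pyran-2-one, via diketo acid chloride 18 (not isolated)
Conditions: 17 (1.2 equiv), 2,6-di-tert-butyl-4-methylpyridine (1.1 equiv), CH2Cl2, −78 °C → rt; then H2O
Reagents that add atoms: none
Why: The nucleophilic carbon of enol ether 17 attacks one acid chloride carbon of 15, or the ketene carbon of the (chlorocarbonyl)ketene that 15 forms by losing HCl to the pyridine base; this makes pyranone C4–C5 and, after loss of Me3SiCl, diketo acid chloride 18. Intermediate 18 enolises at the ethyl ketone, and the enol oxygen attacks the remaining acid chloride in a 6-exo-trig addition–elimination that makes O1–C2 and closes the ring; tautomerisation gives the 4-hydroxy-2-pyranone 19. The closest known reaction type is the condensation of silyl enol ethers with malonyl dichlorides and (chlorocarbonyl)ketenes to 4-hydroxy-2-pyranones. No stereocentre is formed, and the two labile centres of 18 become sp2 carbons. The step needs carbon acylation before oxygen acylation, which is the innate preference of silyl enol ethers towards acid chlorides and ketenes. It needs a single regiochemical outcome, which the symmetry of pentan-3-one secures (methyl at C5, ethyl at C6, bridge already on C3). A second intermolecular acylation should be outrun by the intramolecular lactonisation; the allyl ethers keep both phenols out, and the hindered pyridine takes up the HCl that would otherwise add to the chromene C3=C4 bond.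

Step 12
Reactants: 19 3-{[5,7-bis(allyloxy)-2,2-dimethyl-6-(2-methylpropanoyl)-2H-chromen-8-yl]methyl}-6-ethyl-4-hydroxy-5-methyl-2H-pyran-2-one
Product: 20 3-{[5,7-dihydroxy-2,2-dimethyl-6-(2-methylpropanoyl)-2H-chromen-8-yl]methyl}-6-ethyl-4-hydroxy-5-methyl-2H-pyran-2-one
Conditions: Pd(PPh3)4 (cat.), morpholine (10 equiv), THF, rt
Reagents that add atoms: none
Why: Tsuji–Trost deallylation; zerovalent palladium ionises each aryl allyl ether to a π-allyl complex and a phenoxide, and excess morpholine captures the allyl group irreversibly, under conditions that leave the chromene alkene, the ketone and the pyranone untouched.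

## Compound list

1 | phloroglucinol (benzene-1,3,5-triol) | Oc1cc(O)cc(O)c1 | starting material
2 | isobutyryl chloride (2-methylpropanoyl chloride) | CC(C)C(Cl)=O | starting material
3 | 2-methyl-1-(2,4,6-trihydroxyphenyl)propan-1-one | CC(C)C(=O)c1c(O)cc(O)cc1O | intermediate
4 | 3-chloro-3-methylbut-1-yne | C#CC(C)(C)Cl | starting material
5 | 1-{2,6-dihydroxy-4-[(2-methylbut-3-yn-2-yl)oxy]phenyl}-2-methylpropan-1-one | CC(C)C(=O)c1c(O)cc(OC(C)(C)C#C)cc1O | intermediate
6 | N-{[2,4-dihydroxy-3-(2-methylpropanoyl)-6-((2-methylbut-3-yn-2-yl)oxy)phenyl]methylidene}-N-methylmethanaminium chloride (formed in the flask, not isolated) | CC(C)C(=O)c1c(O)cc(OC(C)(C)C#C)c(C=[N+](C)C)c1O.[Cl-] | intermediate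
7 | 2,4-dihydroxy-3-(2-methylpropanoyl)-6-[(2-methylbut-3-yn-2-yl)oxy]benzaldehyde | CC(C)C(=O)c1c(O)cc(OC(C)(C)C#C)c(C=O)c1O | intermediate
8 | 2,4-bis(allyloxy)-3-(2-methylpropanoyl)-6-[(2-methylbut-3-yn-2-yl)oxy]benzaldehyde | CC(C)C(=O)c1c(OCC=C)cc(OC(C)(C)C#C)c(C=O)c1OCC=C | intermediate
9 | 2,4-bis(allyloxy)-6-hydroxy-5-(3-methylbuta-1,2-dien-1-yl)-3-(2-methylpropanoyl)benzaldehyde (formed in the flask, not isolated) | CC(C)C(=O)c1c(OCC=C)c(C=C=C(C)C)c(O)c(C=O)c1OCC=C | intermediate
10 | 5,7-bis(allyloxy)-2,2-dimethyl-6-(2-methylpropanoyl)-2H-chromene-8-carbaldehyde | O=Cc1c(OCC=C)c(C(=O)C(C)C)c(OCC=C)c2c1OC(C)(C)C=C2 | intermediate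
11 | dimethyl malonate | COC(=O)CC(=O)OC | starting material
12 | dimethyl 2-{[5,7-bis(allyloxy)-2,2-dimethyl-6-(2-methylpropanoyl)-2H-chromen-8-yl]methylidene}malonate | COC(=O)C(=Cc1c(OCC=C)c(C(=O)C(C)C)c(OCC=C)c2c1OC(C)(C)C=C2)C(=O)OC | intermediate
13 | dimethyl 2-{[5,7-bis(allyloxy)-2,2-dimethyl-6-(2-methylpropanoyl)-2H-chromen-8-yl]methyl}malonate | COC(=O)C(Cc1c(OCC=C)c(C(=O)C(C)C)c(OCC=C)c2c1OC(C)(C)C=C2)C(=O)OC | intermediate
14 | 2-{[5,7-bis(allyloxy)-2,2-dimethyl-6-(2-methylpropanoyl)-2H-chromen-8-yl]methyl}malonic acid | OC(=O)C(Cc1c(OCC=C)c(C(=O)C(C)C)c(OCC=C)c2c1OC(C)(C)C=C2)C(O)=O | intermediate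
15 | 2-{[5,7-bis(allyloxy)-2,2-dimethyl-6-(2-methylpropanoyl)-2H-chromen-8-yl]methyl}malonyl dichloride | O=C(Cl)C(Cc1c(OCC=C)c(C(=O)C(C)C)c(OCC=C)c2c1OC(C)(C)C=C2)C(Cl)=O | intermediate
16 | pentan-3-one | CCC(=O)CC | starting material
17 | (Z)-3-(trimethylsilyloxy)pent-2-ene | C/C=C(/CC)O[Si](C)(C)C | intermediate
18 | 2-{[5,7-bis(allyloxy)-2,2-dimethyl-6-(2-methylpropanoyl)-2H-chromen-8-yl]methyl}-4-methyl-3,5-dioxoheptanoyl chloride (mixture of diastereomers at two enolisable centres; formed in the flask, not isolated) | CCC(=O)C(C)C(=O)C(Cc1c(OCC=C)c(C(=O)C(C)C)c(OCC=C)c2c1OC(C)(C)C=C2)C(Cl)=O | intermediate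
19 | 3-{[5,7-bis(allyloxy)-2,2-dimethyl-6-(2-methylpropanoyl)-2H-chromen-8-yl]methyl}-6-ethyl-4-hydroxy-5-methyl-2H-pyran-2-one | CCc1oc(=O)c(Cc2c(OCC=C)c(C(=O)C(C)C)c(OCC=C)c3c2OC(C)(C)C=C3)c(O)c1C | intermediate
20 | 3-{[5,7-dihydroxy-2,2-dimethyl-6-(2-methylpropanoyl)-2H-chromen-8-yl]methyl}-6-ethyl-4-hydroxy-5-methyl-2H-pyran-2-one | CCc1oc(=O)c(Cc2c(O)c(C(=O)C(C)C)c(O)c3c2OC(C)(C)C=C3)c(O)c1C | target

## Step count and least certain steps

Total: 12 steps. Longest linear sequence: 11 steps (steps 1–9, 11 and 12, from phloroglucinol 1); step 10 is a one-step side branch.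

**Step 11 (key step).** The dichloride may be consumed by paths other than a single C-acylation. These are O-acylation of the enol ether, self-condensation of the derived ketene, dealkylative lactonisation of an acid chloride onto the C7 allyl ether, and hydrochlorination of the chromene if HCl is not trapped fast enough. The cause is the bulky 2,6-disubstituted benzyl group on the malonyl carbon, which slows the wanted bimolecular attack.
Fallback: the pyranone is made first and the bridge is closed last. Enol ether 17 is condensed with unsubstituted malonyl dichloride to 6-ethyl-4-hydroxy-5-methyl-2H-pyran-2-one F1. F1 is then joined to aldehyde 10 by a three-component reductive alkylation (L-proline, Hantzsch ester, CH2Cl2, rt): Knoevenagel condensation at pyranone C3 is followed at once by hydride transfer to the alkylidene, which should outrun addition of a second pyranone and cycloaddition to the neighbouring allyl ether. This sets out from 10 (with 17) and rejoins the route at 19, leaving out 12 to 15.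

**Step 2.** Site selectivity may be poor: alkylation at an ortho oxygen, double alkylation, or C-propargylation of the ring. The phenoxide of 3 is ambident and the acidity gap between the hydroxyls is moderate.
Fallback: from 3, para-selective protection with chloromethyl methyl ether and iPr2NEt (a hard electrophile that does not C-alkylate) gives the mono-acetal 1-[2,6-dihydroxy-4-(methoxymethoxy)phenyl]-2-methylpropan-1-one F2. Allylation of both ortho phenols gives 1-[2,6-bis(allyloxy)-4-(methoxymethoxy)phenyl]-2-methylpropan-1-one F3. HCl in methanol then frees the single phenol 1-[2,6-bis(allyloxy)-4-hydroxyphenyl]-2-methylpropan-1-one F4. F4 is annulated with 3-methylbut-2-enal (PhB(OH)2, AcOH, toluene, reflux) to 1-[5,7-bis(allyloxy)-2,2-dimethyl-2H-chromen-6-yl]-2-methylpropan-1-one F5, where only one oxygen can close. F5 is formylated at C8 (POCl3, DMF) and the sequence comes back to the route at 10.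

**Step 5.** At 140 °C the allyl ethers may begin their own Claisen rearrangement, or the aldehyde may degrade before the cascade is complete, since the hydrogen shift and ring closure follow a rate-limiting sigmatropic step.
Fallback: from 8 directly to 10 without heat, by 6-endo hydroarylation of the alkyne with Ph3PAuNTf2 (monovalent gold) in CH2Cl2 at room temperature. The O1–C2 bond is never broken, and no new compound is made.

**Step 9.** The half-converted malonic acid may decarboxylate or lose HCl to a ketene that oligomerises, or an acid chloride may lactonise onto the C7 ether, before both carboxyl groups are converted. Monosubstituted malonyl derivatives are prone to all three.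
Fallback: from 14, silylation with N,O-bis(trimethylsilyl)acetamide gives bis(trimethylsilyl) 2-{[5,7-bis(allyloxy)-2,2-dimethyl-6-(2-methylpropanoyl)-2H-chromen-8-yl]methyl}malonate F6. Oxalyl chloride with catalytic DMF in CH2Cl2 at 0 °C then exchanges each silyl ester for chloride without free HCl, and the route is rejoined at 15.

**Step 12.** The π-allyl palladium complex may be captured by the product instead of morpholine: C3-allylation of the pyranone enolate, or dearomatising C-allylation of the liberated acylphloroglucinol. Both are good soft carbon nucleophiles.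
Fallback: from 19, the allyl ethers are isomerised with hydrogen-activated [Ir(cod)(PMePh2)2]PF6 in THF to the bis(prop-1-enyl) ether 6-ethyl-4-hydroxy-5-methyl-3-{[2,2-dimethyl-6-(2-methylpropanoyl)-5,7-bis(prop-1-enyloxy)-2H-chromen-8-yl]methyl}-2H-pyran-2-one F7. Its enol ethers are hydrolysed with dilute aqueous HCl in acetone at room temperature, which arrives at 20 without any π-allyl intermediate.

## Further compounds

F1 | step 11 | 6-ethyl-4-hydroxy-5-methyl-2H-pyran-2-one | CCc1oc(=O)cc(O)c1C
F2 | step 2 | 1-[2,6-dihydroxy-4-(methoxymethoxy)phenyl]-2-methylpropan-1-one | CC(C)C(=O)c1c(O)cc(OCOC)cc1O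
F3 | step 2 | 1-[2,6-bis(allyloxy)-4-(methoxymethoxy)phenyl]-2-methylpropan-1-one | CC(C)C(=O)c1c(OCC=C)cc(OCOC)cc1OCC=C
F4 | step 2 | 1-[2,6-bis(allyloxy)-4-hydroxyphenyl]-2-methylpropan-1-one | CC(C)C(=O)c1c(OCC=C)cc(O)cc1OCC=C
F5 | step 2 | 1-[5,7-bis(allyloxy)-2,2-dimethyl-2H-chromen-6-yl]-2-methylpropan-1-one | CC(C)C(=O)c1c(OCC=C)cc2OC(C)(C)C=Cc2c1OCC=C
F0 | step 5 | none | none
F6 | step 9 | bis(trimethylsilyl) 2-{[5,7-bis(allyloxy)-2,2-dimethyl-6-(2-methylpropanoyl)-2H-chromen-8-yl]methyl}malonate | C[Si](C)(C)OC(=O)C(Cc1c(OCC=C)c(C(=O)C(C)C)c(OCC=C)c2c1OC(C)(C)C=C2)C(=O)O[Si](C)(C)C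
F7 | step 12 | 6-ethyl-4-hydroxy-5-methyl-3-{[2,2-dimethyl-6-(2-methylpropanoyl)-5,7-bis(prop-1-enyloxy)-2H-chromen-8-yl]methyl}-2H-pyran-2-one (mixture of enol ether geometries) | CCc1oc(=O)c(Cc2c(OC=CC)c(C(=O)C(C)C)c(OC=CC)c3c2OC(C)(C)C=C3)c(O)c1C
A1 | alternative 1 | 1-(5,7-dihydroxy-2,2-dimethyl-2H-chromen-6-yl)-2-methylpropan-1-one | CC(C)C(=O)c1c(O)cc2OC(C)(C)C=Cc2c1O
A2 | alternative 2 | 3-{[5,7-bis(methoxymethoxy)-2,2-dimethyl-6-(2-methylpropanoyl)-2H-chromen-8-yl]methyl}-6-ethyl-2-methoxy-5-methyl-4H-pyran-4-one | CCc1oc(OC)c(Cc2c(OCOC)c(C(=O)C(C)C)c(OCOC)c3c2OC(C)(C)C=C3)c(=O)c1C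
A3 | alternative 2 | 6-ethyl-2,2,5-trimethyl-4H-1,3-dioxin-4-one | CCC1=C(C)C(=O)OC(C)(C)O1
A4 | alternative 2 | {[3-(5,7-bis(methoxymethoxy)-2,2-dimethyl-6-(2-methylpropanoyl)-2H-chromen-8-yl)-1-methoxyprop-1-en-1-yl]oxy}trimethylsilane | COC(O[Si](C)(C)C)=CCc1c(OCOC)c(C(=O)C(C)C)c(OCOC)c2c1OC(C)(C)C=C2
A5 | alternative 2 | 2-methyl-3-oxopent-1-en-1-one (acylketene) | CCC(=O)C(C)=C=O
A6 | alternative 3 | 1-[5,7-bis(methoxymethoxy)-2,2-dimethyl-2H-chromen-6-yl]-2-methylpropan-1-one | CC(C)C(=O)c1c(OCOC)cc2OC(C)(C)C=Cc2c1OCOC
A7 | alternative 3 | 1-{4-bromo-3-[(Z)-3-hydroxy-3-methylbut-1-en-1-yl]-2,6-bis(methoxymethoxy)phenyl}-2-methylpropan-1-one | CC(C)C(=O)c1c(OCOC)cc(Br)c(/C=C\C(C)(C)O)c1OCOC
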